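## The problem

The target 16 is an isoflavan quinone in which a chroman (benzene ring A fused to pyran ring C) carries a 2,3-dimethoxy-1,4-benzoquinone (ring B) on C3, and ring A bears oxygen on four neighbouring carbons (OMe on C6 and C7, a free OH on C8, the ring oxygen O1 on C8a). The only stereocentre is C3 (S), and since nothing else in the molecule can relay to it, it has to be set by a catalyst or reagent and then carried through. C3–H lies α to the quinone, where quinone/quinone methide tautomerism can erase it under base or prolonged acid, whereas with ring B as a protected hydroquinone the centre is an ordinary benzylic C–H, so the quinone should appear last. Ring A is a very electron-rich phenol (O1 para to the C6 methoxy group, the C8 hydroxyl para to C5–H), which rules out forcing oxidants such as (NH4)2Ce(NO3)6 for making the quinone. The pyran ring is attached to ring A through two bonds on neighbouring carbons, C4–C4a and O1–C8a, and C8a is flanked on its other side by the C8 oxygen. An aryl iodide with iodine on C8a therefore has exactly one ortho substituent (the C8 oxygen) and one ortho C–H (C4a), the pattern on which the Catellani reaction (Pd(OAc)2 with norbornene) functionalises the ortho C–H and the ipso carbon in one operation. The bridge C4–C3–C2 is a 1,3-difunctional propane with ring B on its central carbon, whose symmetrical form is a 3-aryloxetane, so C3 can be set by desymmetrisation.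

## Retrosynthesis

**16 to 14 (through 15).** No skeletal bond is cut. The quinone is traced to hydroquinone 15 and this to dibenzyl ether 14, because hydrogenolysis is neutral and the hydroquinone is oxidised far more easily than the ring A phenol. Oxidative demethylation of a tetramethoxy ring B was set aside because ring A would compete. The forward step must debenzylate fully and oxidise only ring B.

**14 to 13.** Only the C8 protecting group changes. A methoxymethyl ether is chosen because the same group directs the metalation that places iodine on C8a, serves as the single ortho blocking group in the key step, and leaves under acid that benzyl ethers and the benzylic C3–H tolerate. A benzyl ether at C8 would save this step but cost two more in making the iodide.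

**13 to 4 and 12.** C4–C4a and O1–C8a are cut together. This removes ring C, divides the molecule into two fragments of similar size, and leaves C3 in an acyclic piece where it is easier to set. Cutting O1–C2 alone (phenol alkylation) or C3–C1' alone would leave the other ring bond to be made in separate steps. The forward reaction is a Catellani relay in which the primary bromide of 12 alkylates C4a and the hydroxyl of 12 then closes onto C8a. It must alkylate before it etherifies and must not disturb C3.

**12 to 10.** The C–Br bond and the O–H are traced back to one C–O bond of oxetane 10, which is achiral. Desymmetrising ring opening with a bromide source under a chiral hydrogen-bond-donor catalyst sets C3 by catalyst control alone. This is simpler than an auxiliary-based alkylation or a diol desymmetrisation followed by functional-group changes. The forward step must tolerate the ortho benzyloxy group of ring B.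

**10 to 8 and 9.** The C3–C1' bond is cut to aryl bromide 8 and 3-bromooxetane 9. A cross-electrophile coupling under NiCl2·glyme and Ir[dF(CF3)ppy]2(dtbbpy)PF6 with visible light joins them directly and keeps 8, the more valuable partner, as the limiting reagent. A route that first turns 8 into a nucleophilic partner needs one more step and an excess of the arene.

**8 to 7 to 5.** Bromide 8 comes from symmetrical arene 7 by a single bromination whose two possible sites are equivalent. Arene 7 comes from quinone 5 by reduction and double benzylation, so ring B keeps the oxygen pattern of the target from a purchasable compound.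

**4 to 2 to 1.** The C8a–I bond is traced to directed ortho-metalation of MOM ether 2, made from phenol 1. The OMOM group outranks the methoxy groups as a director and has only one free ortho position, so the iodine position is fixed by the substrate.

## Roads not taken

Alternative 1: Here the C3–C1' bond and the C4–C4a bond are cut around a two-carbon vinyl unit. In the forward direction the ring B aryllithium A2 adds to vinylboronic acid pinacol ester A1. The resulting boronate complex A3 is treated with the ring A aryl bromide A4 under Pd(OAc)2 and the chiral ferrocenyl diphosphine MandyPhos. A palladium-induced 1,2-aryl shift and reductive elimination then give the secondary benzylic boronate A5. The merit is that one catalytic, enantioselective step joins both arenes and sets C3. The reaction class is also established for aryl migrating groups and aryl electrophiles, so its key step carries less methodological risk than the one chosen here. The weak points are specific to this target: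
- Both aryl partners are ortho-oxygenated and hindered, with A2 hindered at the migrating carbon and A4 hindered next to the silyl ether, which is where this coupling loses rate and selectivity.
- Boronate A5 still lacks C2 and the pyran ring. A Matteson homologation, oxidation, desilylation and a Mitsunobu closure are needed before the deprotection steps, giving a route of about twelve steps.

The chosen plan is weaker on precedent. Against that it sets ring closure in the key step itself, a C3 fixed beforehand on a substrate class squarely within the scope of the desymmetrisation, and nine steps overall.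

Alternative 2: Here the C3–C1' bond is cut, and C4 is temporarily tied to a ring B oxygen. Quinone 5 and the ring A chromene A6 combine under stoichiometric TiCl2(OiPr)2 with TADDOL (tetravalent titanium) to give the cis-fused pterocarpan phenol A7. Hydrogenolysis of the benzylic C–O bond and the benzyl ether, then oxidation, would finish the synthesis. The merits are real. Ring B enters directly as 5 with its oxygen pattern in place, the reaction type is known for alkoxyquinones and chromenes, and only two operations follow A7. On step count this road is comparable to or slightly shorter than the chosen one. The weak points: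
- The chiral Lewis acid is stoichiometric.
- Enantioselectivity in this manifold depends on the substrate, and quinone 5, with two donor methoxy groups, is less electrophilic than the monoalkoxyquinones for which the method works best.
- [2+2] and [5+2] modes of addition compete with the desired one.
- The trioxygenated chromene A6 is acid-sensitive and needs several steps of its own.

The chosen plan sets against this a catalytic, catalyst-controlled origin of C3 and a regiochemistry fixed by the substitution pattern of the iodide, not by Lewis-acid-dependent periselectivity.

Alternative 3: Here the quinone ring itself is disconnected. Dimethyl squarate A8 takes up the deprotonated chroman alkyne A9 to give the alkynyl hydroxycyclobutenone A10. Heating A10 in toluene expands the four-membered ring to the six-membered quinone ring and gives the quinone MOM ether A11. The merits are that the quinone regiochemistry is guaranteed, no redox step or benzyl group is needed, and the ring expansion is well known. In how the quinone is made this road is better than the chosen one. The weak points: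
- The method does not address the harder problems. Alkyne A9 already contains ring C and the C3 stereocentre and would need its own enantioselective synthesis, with a propargylic centre at risk during alkyne installation.
- The last step is an acidic deprotection of A11, performed on a quinone whose α-C–H is the one configurationally fragile site.

The chosen plan pays with a hydrogenolysis/oxidation at the end, but builds ring C and attaches ring B in one step and keeps C3 robust until the final operation.

Key step: step 7

Assumption: 3-bromooxetane and 2,3-dimethoxy-1,4-benzoquinone are treated as purchasable, and the squaramide antipode that gives the S series is identified by assigning the absolute configuration of 12 once; both antipodes of the catalyst are accessible.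

## Route

Step 1
Reactants: 1 2,3-dimethoxyphenol
Product: 2 1,2-dimethoxy-3-(methoxymethoxy)benzene
Conditions: MOMCl, iPr2NEt, CH2Cl2, 0 °C to rt
Reagents that add atoms: chloromethyl methyl ether, COCCl
Why: O-alkylation of a phenol with an α-chloro ether (Williamson-type acetal formation) is routine; the MOM group is chosen because it is the strongest ortho director on the ring for step 2.

Step 2
Reactants: 2 1,2-dimethoxy-3-(methoxymethoxy)benzene
Product: 4 1-iodo-3,4-dimethoxy-2-(methoxymethoxy)benzene, via aryllithium 3 (not isolated)
Conditions: n-BuLi, THF, 0 °C; then I2, THF, −78 °C to rt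
Reagents that add atoms: iodine, II
Why: Directed ortho-metalation: the OMOM group chelates lithium and directs deprotonation to its only free ortho position (the future C8a) in preference to the site beside the weaker methoxy director. Iodinolysis of the aryllithium then places iodine there.

Step 3
Reactants: 5 2,3-dimethoxy-1,4-benzoquinone
Product: 7 1,4-bis(benzyloxy)-2,3-dimethoxybenzene, via hydroquinone 6 (not isolated)
Conditions: Na2S2O4, EtOAc/H2O, rt; then BnBr, K2CO3, DMF, 60 °C (crude hydroquinone kept under N2)
Reagents that add atoms: benzyl bromide, BrCc1ccccc1
Why: Dithionite reduction of a quinone to its hydroquinone followed by double Williamson benzylation; telescoping avoids handling the air-sensitive hydroquinone.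

Step 4
Reactants: 7 1,4-bis(benzyloxy)-2,3-dimethoxybenzene
Product: 8 1,4-bis(benzyloxy)-5-bromo-2,3-dimethoxybenzene
Conditions: NBS (1.0 equiv), MeCN, 0 °C to rt
Reagents that add atoms: N-bromosuccinimide, O=C1CCC(=O)N1Br
Why: Electrophilic aromatic bromination of a tetra-alkoxybenzene; the two free positions are equivalent by symmetry, so only the stoichiometry has to be controlled to avoid dibromination.

Step 5
Reactants: 8 1,4-bis(benzyloxy)-5-bromo-2,3-dimethoxybenzene; 9 3-bromooxetane
Product: 10 3-[2,5-bis(benzyloxy)-3,4-dimethoxyphenyl]oxetane
Conditions: Ir[dF(CF3)ppy]2(dtbbpy)PF6 (1 mol%), NiCl2·glyme (5 mol%), 4,4'-di-tert-butyl-2,2'-bipyridine (5 mol%), (Me3Si)3SiH, Na2CO3, DME, blue LEDs, rt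
Reagents that add atoms: none
Why: Nickel/photoredox cross-electrophile coupling: a silyl radical abstracts bromine from 9 and the oxetan-3-yl radical is captured by the aryl nickel species formed from 8, a method established for aryl bromides with strained secondary heterocyclic bromides. The conditions are neutral and at room temperature, so the benzyl and methyl ethers are spectators.

Step 6
Reactants: 10 3-[2,5-bis(benzyloxy)-3,4-dimethoxyphenyl]oxetane
Product: 12 (2S)-2-[2,5-bis(benzyloxy)-3,4-dimethoxyphenyl]-3-bromopropan-1-ol, via trimethylsilyl ether 11 (not isolated)
Conditions: TMSBr (1.2 equiv), chiral arylpyrrolidine-derived squaramide (5 mol%), t-BuOMe, −78 °C; then aq. citric acid, THF, 0 °C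
Reagents that add atoms: bromotrimethylsilane, C[Si](C)(C)Br
Why: Enantioselective desymmetrising ring opening of a 3-aryloxetane: the squaramide binds bromide and delivers it to one of the two enantiotopic CH2 groups of the O-silylated oxetanium ion, so the catalyst antipode alone decides the configuration of the future C3 (the antipode giving S is used). The substitution occurs at CH2, not at the stereogenic carbon, and the primary silyl ether is cleaved in the mild acidic work-up.

Step 7
Reactants: 4 1-iodo-3,4-dimethoxy-2-(methoxymethoxy)benzene; 12 (2S)-2-[2,5-bis(benzyloxy)-3,4-dimethoxyphenyl]-3-bromopropan-1-ol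
Product: 13 (3S)-3-[2,5-bis(benzyloxy)-3,4-dimethoxyphenyl]-6,7-dimethoxy-8-(methoxymethoxy)chromane
Conditions: Pd(OAc)2 (10 mol%), XPhos (20 mol%), norbornene (1.5 equiv), Cs2CO3 (3 equiv), 1,4-dioxane, 100 °C; 4 in slight excess (1.2 equiv)
Reagents that add atoms: none
Why: Proposed new method: Zerovalent palladium inserts into the C8a–I bond of 4; norbornene carbopalladation and C–H palladation at C4a (the only free ortho position, C8 being blocked by OMOM) give a five-membered divalent palladacycle, and SN2-type oxidative addition of the primary bromide of 12 to tetravalent palladium followed by reductive elimination forms C4–C4a. The aryl group, now substituted at both ortho positions, extrudes norbornene by β-carbon elimination, and the aryl palladium species takes up the tethered alkoxide and closes the pyran ring by C(aryl)–O reductive elimination at the ipso carbon (six-membered ring closure through a seven-membered oxapalladacycle). The closest known reactions are Catellani annulations that pair ortho-alkylation with ipso C–O closure from epoxides (five-membered dihydrobenzofurans) or with ipso amination from bromoalkylamines (tetrahydroquinolines), and the stand-alone palladium-catalysed cyclisation of 3-(2-halophenyl)propanols to chromans; this step merges the two. No stereocentre is formed: C3 is β to both reacting carbons, has no hydrogen acidic enough for carbonate, and is carried through unchanged. The step needs alkylation before etherification, which the relay enforces because norbornene insertion into the first aryl palladium iodide is faster than direct C–O coupling. It also needs C–O reductive elimination to outrun β-hydride elimination of the primary alkoxide, for which the bulky dialkylbiaryl phosphine is chosen, and a weak carbonate base so that free 12 is not driven back to the oxetane or to the allylic alcohol before it is consumed.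

Step 8
Reactants: 13 (3S)-3-[2,5-bis(benzyloxy)-3,4-dimethoxyphenyl]-6,7-dimethoxy-8-(methoxymethoxy)chromane
Product: 14 (3S)-3-[2,5-bis(benzyloxy)-3,4-dimethoxyphenyl]-6,7-dimethoxychroman-8-ol
Conditions: HCl (2 M in MeOH), MeOH/THF, 40 °C
Reagents that add atoms: none
Why: Acid-catalysed acetal exchange (methanolysis of the MOM ether) frees the C8 phenol; benzyl and methyl aryl ethers and the benzylic C3–H are stable to dilute methanolic acid.

Step 9
Reactants: 14 (3S)-3-[2,5-bis(benzyloxy)-3,4-dimethoxyphenyl]-6,7-dimethoxychroman-8-ol
Product: 16 5-[(3S)-8-hydroxy-6,7-dimethoxychroman-3-yl]-2,3-dimethoxycyclohexa-2,5-diene-1,4-dione (target), via hydroquinone 15 (not isolated)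
Conditions: H2 (1 atm), Pd/C, EtOAc/MeOH, rt; filtration under N2; then FeCl3 (2.1 equiv), H2O/EtOAc, 0 °C, short contact
Reagents that add atoms: none
Why: Hydrogenolysis of the two benzyl ethers releases the dimethoxyhydroquinone, which is oxidised at a much lower potential than the ring A monophenol, so two equivalents of a one-electron oxidant should stop at the para-quinone. Neither operation touches C3, and the quinone, whose α-C–H is the only racemisation-prone site in the series, is formed in the last step.

## Compound list

1 | 2,3-dimethoxyphenol | COc1cccc(O)c1OC | starting material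
2 | 1,2-dimethoxy-3-(methoxymethoxy)benzene | COCOc1cccc(OC)c1OC | intermediate
3 | [3,4-dimethoxy-2-(methoxymethoxy)phenyl]lithium | [Li]c1ccc(OC)c(OC)c1OCOC | intermediate
4 | 1-iodo-3,4-dimethoxy-2-(methoxymethoxy)benzene | COCOc1c(I)ccc(OC)c1OC | intermediate
5 | 2,3-dimethoxy-1,4-benzoquinone | COC1=C(OC)C(=O)C=CC1=O | starting material
6 | 2,3-dimethoxybenzene-1,4-diol | COc1c(O)ccc(O)c1OC | intermediate
7 | 1,4-bis(benzyloxy)-2,3-dimethoxybenzene | COc1c(OCc2ccccc2)ccc(OCc2ccccc2)c1OC | intermediate
8 | 1,4-bis(benzyloxy)-5-bromo-2,3-dimethoxybenzene | COc1c(OC)c(OCc2ccccc2)c(Br)cc1OCc1ccccc1 | intermediate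
9 | 3-bromooxetane | BrC1COC1 | starting material
10 | 3-[2,5-bis(benzyloxy)-3,4-dimethoxyphenyl]oxetane | COc1c(OC)c(OCc2ccccc2)cc(C2COC2)c1OCc1ccccc1 | intermediate
11 | {(2S)-2-[2,5-bis(benzyloxy)-3,4-dimethoxyphenyl]-3-bromopropoxy}trimethylsilane | C[Si](C)(C)OC[C@@H](CBr)c1cc(OCc2ccccc2)c(OC)c(OC)c1OCc1ccccc1 | intermediate
12 | (2S)-2-[2,5-bis(benzyloxy)-3,4-dimethoxyphenyl]-3-bromopropan-1-ol | OC[C@@H](CBr)c1cc(OCc2ccccc2)c(OC)c(OC)c1OCc1ccccc1 | intermediate
13 | (3S)-3-[2,5-bis(benzyloxy)-3,4-dimethoxyphenyl]-6,7-dimethoxy-8-(methoxymethoxy)chromane | COc1c(OC)c(OCc2ccccc2)cc([C@H]2COc3c(cc(OC)c(OC)c3OCOC)C2)c1OCc1ccccc1 | intermediate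
14 | (3S)-3-[2,5-bis(benzyloxy)-3,4-dimethoxyphenyl]-6,7-dimethoxychroman-8-ol | COc1c(OC)c(OCc2ccccc2)cc([C@H]2COc3c(cc(OC)c(OC)c3O)C2)c1OCc1ccccc1 | intermediate
15 | 2-[(3S)-8-hydroxy-6,7-dimethoxychroman-3-yl]-5,6-dimethoxybenzene-1,4-diol | COc1c(OC)c(O)cc([C@H]2COc3c(cc(OC)c(OC)c3O)C2)c1O | intermediate
16 | 5-[(3S)-8-hydroxy-6,7-dimethoxychroman-3-yl]-2,3-dimethoxycyclohexa-2,5-diene-1,4-dione | COC1=C(OC)C(=O)C([C@H]2COc3c(cc(OC)c(OC)c3O)C2)=CC1=O | target

## Step count and risks

Total: 9 steps. Longest linear sequence: 7 steps (5 to 16 through steps 3 to 9); the ring A iodide 4 is made in 2 steps and joins at step 7.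

**Step 7 (key step).** Three processes may defeat it:
- Base may consume the free bromo alcohol before the relay does, by reclosure to the oxetane or by dehydrobromination at the benzylic β-hydrogen.
- β-Hydride elimination at the palladium alkoxide stage may compete, which would end in ipso reduction and not in C–O bond formation.
- Oxidative addition of the β-branched bromide to the palladacycle may be slow, which would let aryl–aryl coupling of 4 compete.

The fallback uses known chemistry only, sets out from 2 and 12, and returns at 13. Aryllithium 3, generated from 2 as in step 2, is quenched with B(OMe)3 to the dimethyl arylboronate F1, which is oxidised in the same flask with H2O2/NaOH to 3,4-dimethoxy-2-(methoxymethoxy)phenol F2. NBS with catalytic iPr2NH brominates the only free position ortho to the hydroxyl and gives 6-bromo-3,4-dimethoxy-2-(methoxymethoxy)phenol F3. Mitsunobu coupling (PPh3, DIAD, THF) of F3 with the primary alcohol of 12 gives the bromoaryl bromoalkyl ether F4 and so forms O1–C8a without touching C3. n-BuLi at −100 °C exchanges the aryl bromide, and the resulting aryllithium F5 displaces the primary bromide in a Parham cycloalkylation (6-exo-tet) that forms C4–C4a and gives 13.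

**Step 6.** The ortho benzyloxy group may disturb the arrangement of oxetanium ion, bromide and catalyst, and an uncatalysed background opening by TMSBr would then erode the enantioselectivity. The fallback sets out from 10 and returns at 12. Aqueous HBr in THF at 0 °C opens the oxetane without a catalyst to the racemic bromo alcohol F6, which is resolved by preparative chromatography on a chiral stationary phase to give 12. The unwanted (2R)-bromo alcohol F7 is closed back to achiral 10 with KOtBu in THF and recycled.

**Step 5.** Oxidative addition of the very electron-rich, ortho-substituted bromide may lag behind radical generation, which would lead to hydrodebromination of 8 and to dimerisation or reduction of the oxetanyl radical. The fallback sets out from 8 and returns at 10. Palladium-catalysed borylation (Pd(OAc)2, XPhos, B2(OH)4, KOAc, EtOH, 80 °C) gives [2,5-bis(benzyloxy)-3,4-dimethoxyphenyl]boronic acid F8. This is coupled with commercial 3-iodooxetane in an alkyl–aryl Suzuki reaction (NiI2, trans-2-aminocyclohexanol hydrochloride, NaN(SiMe3)2, iPrOH, 80 °C) to give 10.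

**Step 9.** FeCl3 may also attack the ring A phenol (a 2,6-dialkoxyphenol with a free para position) by oxidative coupling, or hydrogenolysis of the benzyl ether flanked by two substituents may be incomplete. The fallback sets out from 13 and returns at 16. With ring A still protected, hydrogenolysis (H2, Pd/C) gives the hydroquinone MOM ether F9, which FeCl3 oxidises without a competing phenol to the quinone MOM ether F10, the same compound that alternative 3 reaches as A11. The MOM group is then removed with p-TsOH in MeOH at 40 °C, chloride-free so that no hydrogen halide adds to the quinone, with short exposure to limit tautomerisation at C3.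

## Further compounds

F1 | step 7 | dimethyl [3,4-dimethoxy-2-(methoxymethoxy)phenyl]boronate | COCOc1c(B(OC)OC)ccc(OC)c1OC
F2 | step 7 | 3,4-dimethoxy-2-(methoxymethoxy)phenol | COCOc1c(O)ccc(OC)c1OC
F3 | step 7 | 6-bromo-3,4-dimethoxy-2-(methoxymethoxy)phenol | COCOc1c(O)c(Br)cc(OC)c1OC
F4 | step 7 | 1,4-bis(benzyloxy)-5-{(2S)-1-bromo-3-[2-bromo-4,5-dimethoxy-6-(methoxymethoxy)phenoxy]propan-2-yl}-2,3-dimethoxybenzene | COCOc1c(OC[C@@H](CBr)c2cc(OCc3ccccc3)c(OC)c(OC)c2OCc2ccccc2)c(Br)cc(OC)c1OC
F5 | step 7 | [2-{(2S)-2-[2,5-bis(benzyloxy)-3,4-dimethoxyphenyl]-3-bromopropoxy}-4,5-dimethoxy-3-(methoxymethoxy)phenyl]lithium | COCOc1c(OC[C@@H](CBr)c2cc(OCc3ccccc3)c(OC)c(OC)c2OCc2ccccc2)c([Li])cc(OC)c1OC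
F6 | step 6 | racemic 2-[2,5-bis(benzyloxy)-3,4-dimethoxyphenyl]-3-bromopropan-1-ol | OCC(CBr)c1cc(OCc2ccccc2)c(OC)c(OC)c1OCc1ccccc1
F7 | step 6 | (2R)-2-[2,5-bis(benzyloxy)-3,4-dimethoxyphenyl]-3-bromopropan-1-ol | OC[C@H](CBr)c1cc(OCc2ccccc2)c(OC)c(OC)c1OCc1ccccc1
F8 | step 5 | [2,5-bis(benzyloxy)-3,4-dimethoxyphenyl]boronic acid | OB(O)c1cc(OCc2ccccc2)c(OC)c(OC)c1OCc1ccccc1
F9 | step 9 | 2-[(3S)-6,7-dimethoxy-8-(methoxymethoxy)chroman-3-yl]-5,6-dimethoxybenzene-1,4-diol | COc1c(OC)c(O)cc([C@H]2COc3c(cc(OC)c(OC)c3OCOC)C2)c1O
F10 | step 9 | 5-[(3S)-6,7-dimethoxy-8-(methoxymethoxy)chroman-3-yl]-2,3-dimethoxycyclohexa-2,5-diene-1,4-dione | COC1=C(OC)C(=O)C([C@H]2COc3c(cc(OC)c(OC)c3OCOC)C2)=CC1=O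
A1 | alternative 1 | 4,4,5,5-tetramethyl-2-vinyl-1,3,2-dioxaborolane | C=CB1OC(C)(C)C(C)(C)O1
A2 | alternative 1 | [2,5-bis(benzyloxy)-3,4-dimethoxyphenyl]lithium | [Li]c1cc(OCc2ccccc2)c(OC)c(OC)c1OCc1ccccc1
A3 | alternative 1 | lithium [2,5-bis(benzyloxy)-3,4-dimethoxyphenyl](vinyl)(pinacolato)borate | [Li+].C=C[B-]1(OC(C)(C)C(C)(C)O1)c1cc(OCc2ccccc2)c(OC)c(OC)c1OCc1ccccc1
A4 | alternative 1 | [2-(benzyloxy)-6-bromo-3,4-dimethoxyphenoxy](tert-butyl)dimethylsilane | Brc1cc(OC)c(OC)c(OCc2ccccc2)c1O[Si](C)(C)C(C)(C)C
A5 | alternative 1 | 2-{(1S)-1-[2,5-bis(benzyloxy)-3,4-dimethoxyphenyl]-2-[3-(benzyloxy)-2-{[tert-butyl(dimethyl)silyl]oxy}-4,5-dimethoxyphenyl]ethyl}-4,4,5,5-tetramethyl-1,3,2-dioxaborolane | CC1(C)OB(OC1(C)C)[C@@H](Cc1cc(OC)c(OC)c(OCc2ccccc2)c1O[Si](C)(C)C(C)(C)C)c1cc(OCc2ccccc2)c(OC)c(OC)c1OCc1ccccc1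
A6 | alternative 2 | 8-(benzyloxy)-6,7-dimethoxy-2H-chromene | COc1cc2c(OCC=C2)c(OCc2ccccc2)c1OC
A7 | alternative 2 | cis-4-(benzyloxy)-8-hydroxy-2,3,9,10-tetramethoxypterocarpan, C6a configured as C3 of the target | COc1c(OC)c(O)cc2c1O[C@@H]1c3cc(OC)c(OC)c(OCc4ccccc4)c3OC[C@H]21
A8 | alternative 3 | dimethyl squarate (3,4-dimethoxycyclobut-3-ene-1,2-dione) | COC1=C(OC)C(=O)C1=O
A9 | alternative 3 | (3S)-3-ethynyl-6,7-dimethoxy-8-(methoxymethoxy)chromane | C#C[C@H]1COc2c(cc(OC)c(OC)c2OCOC)C1
A10 | alternative 3 | 4-hydroxy-2,3-dimethoxy-4-{[(3S)-6,7-dimethoxy-8-(methoxymethoxy)chroman-3-yl]ethynyl}cyclobut-2-en-1-one, either configuration at the carbinol carbon | COC1=C(OC)C(O)(C#C[C@H]2COc3c(cc(OC)c(OC)c3OCOC)C2)C1=O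
A11 | alternative 3 | 5-[(3S)-6,7-dimethoxy-8-(methoxymethoxy)chroman-3-yl]-2,3-dimethoxycyclohexa-2,5-diene-1,4-dione | COC1=C(OC)C(=O)C([C@H]2COc3c(cc(OC)c(OC)c3OCOC)C2)=CC1=O
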